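**Remark:** briarane numbering (C1–C20 of the target) is used for all intermediates. Compounds 17–21 are carried as mixtures at C10; that centre is fixed in step 15.

## Retrosynthetic overview

1. The three acetates come last from tetraol 38. The γ-lactone (C7–O–C19) is closed directly after ring B.
2. Ring B (ten-membered) is closed at C6–C7 by an intramolecular Nozaki–Hiyama–Kishi reaction of a (Z)-vinyl iodide with the C7 aldehyde. C8 (with C7 and C17–C19) is joined to C9 by an aldol reaction of a malic-acid-derived dioxolanone enolate.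
3. Ring A (C1, C10–C14) is made first, by a [3+3] annulation that forms C10–C11 and C13–C14. The enabling feature is the 1,4-dioxygenation of ring A (C11–O and C14–O across C12–C13) together with the carboxyl-level carbon C9 on C10. This makes C10 an enolate carbon, C14 an ester carbon, and C11–C13 a ketone homoenolate delivered by an acryloylsilane.
4. The quaternary C1 is set by Fráter–Seebach alkylation, and the C2 and C14 carbinols by Corey–Bakshi–Shibata reductions. A temporary di-tert-butylsilylene bridge between O2 and O14 locks the chair of ring A, which controls C10 and the face of the C11 epoxidation.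
5. Ring order: A (step 10), temporary silylene and dioxolanone rings, epoxide (step 23), B and lactone (step 26).

Key step: step 10

## Route

Step 1
Reactants: 1 methyl (S)-3-hydroxybutanoate
Product: 2 methyl (2S,3S)-3-hydroxy-2-methylbutanoate
Conditions: LiN(iPr)2 (2.1 equiv), THF, −50 → −20 °C; MeI, DMPU, −50 → 0 °C
Reagents that add atoms: iodomethane, CI
Why: Fráter–Seebach alkylation: the lithium-chelated dianion is methylated on the enolate face opposite the C3 methyl group, which sets the new centre 2,3-anti, i.e. (2S).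

Step 2
Reactants: 2 methyl (2S,3S)-3-hydroxy-2-methylbutanoate; 3 2-bromo-N,N-dimethylacetamide
Product: 4 methyl (2S,3S)-2-[2-(dimethylamino)-2-oxoethyl]-3-hydroxy-2-methylbutanoate
Conditions: LiN(iPr)2 (2.2 equiv), THF/DMPU, −78 → −20 °C; then 3, −78 → −10 °C
Reagents that add atoms: none
Why: second Fráter–Seebach alkylation: the electrophile again enters the chelated dianion anti to the C3 substituent, so the quaternary carbon (C1 of the target) is formed with the configuration needed later; an amide is used because it neither lactonises with the alkoxide nor acts as an acylating group in step 10.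

Step 3
Reactants: 4 methyl (2S,3S)-2-[2-(dimethylamino)-2-oxoethyl]-3-hydroxy-2-methylbutanoate
Product: 5 methyl (2S)-2-acetyl-4-(dimethylamino)-2-methyl-4-oxobutanoate
Conditions: Dess–Martin periodinane, NaHCO3, CH2Cl2, 0 → 23 °C
Reagents that add atoms: none
Why: Dess–Martin oxidation removes the carbinol centre that has done its work; the quaternary centre has no α-hydrogen and cannot epimerise.

Step 4
Reactants: 6 prop-2-yn-1-ol
Product: 7 (Z)-3-iodo-2-methylprop-2-en-1-ol
Conditions: MeMgBr (2.5 equiv), CuI (10 mol %), THF, −10 → 23 °C; then I2, −20 → 0 °C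
Reagents that add atoms: methylmagnesium bromide, C[Mg]Br; iodine, II
Why: copper-catalysed anti-carbomagnesiation of the propargylic magnesium alkoxide gives a five-membered vinylmagnesium chelate that is iodinated with retention, which fixes the Z geometry (iodine cis to CH2OH).

Step 5
Reactants: 7 (Z)-3-iodo-2-methylprop-2-en-1-ol
Product: 8 (Z)-3-bromo-1-iodo-2-methylprop-1-ene
Conditions: CBr4, PPh3, CH2Cl2, 0 °C
Reagents that add atoms: carbon tetrabromide, BrC(Br)(Br)Br
Why: Appel bromination at the primary allylic carbon by SN2 without allylic shift; the alkene geometry is untouched.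

Step 6
Reactants: 5 methyl (2S)-2-acetyl-4-(dimethylamino)-2-methyl-4-oxobutanoate; 8 (Z)-3-bromo-1-iodo-2-methylprop-1-ene
Product: 9 methyl (2S,6Z)-2-[2-(dimethylamino)-2-oxoethyl]-7-iodo-2,6-dimethyl-3-oxohept-6-enoate
Conditions: LiN(iPr)2 (1.05 equiv), THF, −78 °C; then 8, DMPU, −78 → −40 °C
Reagents that add atoms: none
Why: the kinetic lithium enolate of the methyl ketone (C3; the amide α-CH is far less acidic and C1 is quaternary) is alkylated by the allylic bromide in an SN2 reaction; no stereocentre is formed and the Z-vinyl iodide is carried over.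

Step 7
Reactants: 9 methyl (2S,6Z)-2-[2-(dimethylamino)-2-oxoethyl]-7-iodo-2,6-dimethyl-3-oxohept-6-enoate
Product: 10 methyl (2S,3R,6Z)-2-[2-(dimethylamino)-2-oxoethyl]-3-hydroxy-7-iodo-2,6-dimethylhept-6-enoate
Conditions: (S)-2-methyl-CBS-oxazaborolidine (0.5 equiv), catecholborane (1.5 equiv), toluene/CH2Cl2, −78 → −40 °C
Reagents that add atoms: none
Why: Corey–Bakshi–Shibata reduction: the ketone is flanked by the quaternary carbon (large) and a CH2 group (small), so the (S)-oxazaborolidine should give the (3R)-alcohol, which is the C2 configuration of the target.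

Step 8
Reactants: 10 methyl (2S,3R,6Z)-2-[2-(dimethylamino)-2-oxoethyl]-3-hydroxy-7-iodo-2,6-dimethylhept-6-enoate
Product: 11 3-O-trimethylsilyl ether of 10
Conditions: TMSCl, imidazole, CH2Cl2, 0 °C
Reagents that add atoms: chlorotrimethylsilane, C[Si](C)(C)Cl
Why: silylation; a trimethylsilyl ether survives LiN(iPr)2 at −78 °C and can later be cleaved beside a tert-butyldimethylsilyl enol ether.

Step 9
Reactants: 12 1-methoxypropa-1,2-diene (methoxyallene)
Product: 14 1-[tert-butyl(dimethyl)silyl]prop-2-en-1-one, via 1-silyl-1-methoxyallene 13 (not isolated)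
Conditions: n-BuLi, THF, −78 °C; TBSCl, −78 → 0 °C; then 1 M aq. HCl, THF, 0 °C
Reagents that add atoms: tert-butyldimethylsilyl chloride, CC(C)(C)[Si](C)(C)Cl; water, O
Why: α-lithiation of the alkoxyallene, C-silylation and hydrolysis of the allenyl enol ether is the standard route to α,β-unsaturated acylsilanes; the reagent is used fresh.

Step 10
Reactants: 11 3-O-trimethylsilyl ether of 10; 14 1-[tert-butyl(dimethyl)silyl]prop-2-en-1-one
Product: 17 ring-A ketone with Δ11(12) tert-butyldimethylsilyl enol ether (C14 ketone; C10 carboxamide), via lithium alkoxide 1,2-adduct 15 (not isolated), via siloxyallyl lithium 16 (not isolated)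
Conditions: LiN(iPr)2 (1.1 equiv), THF, −78 °C, 1 h; 14 (1.3 equiv), −85 °C; warm to −30 °C over 2 h; AcOH, −78 °C
Reagents that add atoms: none
Why: Proposed new method: the lithium amide enolate of 11 (C10) adds 1,2 to the acylsilane carbonyl (C11), the α-silyl alkoxide 15 undergoes a 1,2-Brook shift to the siloxyallyl lithium 16 (a ketone homoenolate), and its γ-carbon (C13) acylates the C14 methyl ester in a Dieckmann-type closure with loss of methoxide. The closest known reaction type is the Brook-rearrangement-mediated [3+2] annulation of acryloylsilanes with ketone enolates, together with the γ-alkylation of 1-siloxyallyl lithiums; new here are the ester as terminating electrophile and the six-membered ring. Ring A closes 6-exo-trig at the ester carbonyl (C13 to C14); attack through the α-carbon (C11) would give a four-membered ring and is excluded. The only new stereocentre, C10, is not controlled here and is fixed under thermodynamic control in step 15, while C1 and C2 are untouched. The step needs 1,2- rather than 1,4-addition (lithium enolate at −85 °C on a carbonyl as electrophilic as an aldehyde) and a Brook shift faster than retro-addition (allylic stabilisation of the carbanion). It also needs acylation at C14 only, which the substrate secures because C9 is an amide that the stabilised allyl anion does not attack and C10 is the sole enolisable position of 11.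

Step 11
Reactants: 17 ring-A ketone with Δ11(12) silyl enol ether
Product: 18 (14S)-2,14-diol (Δ11(12) silyl enol ether retained)
Conditions: (R)-2-methyl-CBS-oxazaborolidine (1.0 equiv), catecholborane (2.5 equiv), toluene, −78 → −40 °C; then K2CO3, MeOH, 0 °C
Reagents that add atoms: none
Why: Corey–Bakshi–Shibata reduction of the C14 ketone (quaternary C1 large, C13 H2 small): the (R)-oxazaborolidine should give the (14S)-alcohol with O14 syn to O2, against the ring's preference for axial attack; methanolysis in the work-up removes the trimethylsilyl ether.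

Step 12
Reactants: 18 (14S)-2,14-diol
Product: 19 2,14-O-di-tert-butylsilylene acetal
Conditions: tBu2Si(OTf)2, 2,6-lutidine, CH2Cl2, 0 °C
Reagents that add atoms: di-tert-butylsilyl bis(trifluoromethanesulfonate), CC(C)(C)[Si](OS(=O)(=O)C(F)(F)F)(OS(=O)(=O)C(F)(F)F)C(C)(C)C
Why: silylene acetal formation of the syn-1,3-diol; the six-membered dioxasilinane (C3 and C13 equatorial on it) locks ring A in the chair with O14 axial, C2 equatorial and the C1 methyl axial, which later controls C10 and C11.

Step 13
Reactants: 19 2,14-O-di-tert-butylsilylene acetal (C10 carboxamide)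
Product: 20 primary alcohol (C9 H2OH)
Conditions: LiNH2BH3 (4 equiv, from BH3·NH3 and n-BuLi), THF, 0 → 23 °C
Reagents that add atoms: none
Why: lithium amidotrihydroborate reduces tertiary amides to primary alcohols with C–N cleavage and leaves the enol silane, the silylene and the vinyl iodide alone.

Step 14
Reactants: 20 primary alcohol
Product: 21 9-O-(4-methoxybenzyl) ether
Conditions: NaH, 4-methoxybenzyl chloride, Bu4NI (cat.), THF/DMF, 0 → 23 °C
Reagents that add atoms: 4-methoxybenzyl chloride, COc1ccc(CCl)cc1
Why: Williamson etherification of the only free hydroxyl; an ether, unlike an ester, is not prone to β-elimination once C11 is a ketone.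

Step 15
Reactants: 21 9-O-(4-methoxybenzyl) ether
Product: 22 C11 ketone with C10 configured as in the target
Conditions: 1 M aq. HCl, THF, 0 → 23 °C, until the C10 ratio is constant
Reagents that add atoms: none
Why: acid hydrolysis of the enol silane and equilibration of C10 through the enol: in the locked chair the CH2OPMB group is equatorial (trans to the C2 branch), the axial position being 1,3-diaxial to O14, so C10 is set as in the target.

Step 16
Reactants: 22 C11 ketone
Product: 23 C11 exocyclic methylene compound (C20 installed)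
Conditions: Zn, CH2Br2, TiCl4 (preformed Takai–Lombardo reagent), THF/CH2Cl2, 0 → 23 °C
Reagents that add atoms: dibromomethane, BrCBr
Why: Takai–Lombardo methylenation, a non-basic carbonyl olefination that avoids C10 epimerisation and β-elimination of the ether.

Step 17
Reactants: 23 C11 exocyclic methylene compound
Product: 24 primary alcohol (C9 H2OH)
Conditions: DDQ, CH2Cl2/pH 7 phosphate buffer (10:1), 0 °C
Reagents that add atoms: none
Why: oxidative cleavage of the 4-methoxybenzyl ether; the silylene, the vinyl iodide and the 1,1-disubstituted alkene are inert.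

Step 18
Reactants: 24 primary alcohol
Product: 25 C9 aldehyde (β,γ-unsaturated)
Conditions: Dess–Martin periodinane, NaHCO3, CH2Cl2, 0 °C; used at once without chromatography
Reagents that add atoms: none
Why: Dess–Martin oxidation under buffered, non-basic conditions should give the aldehyde without migration of the alkene or loss of the C10 configuration.

Step 19
Reactants: 26 dimethyl (S)-malate
Product: 27 dimethyl (2S,3R)-2-hydroxy-3-methylbutanedioate
Conditions: LiN(SiMe3)2 (2.2 equiv), THF, −78 → −20 °C; MeI, −78 → 0 °C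
Reagents that add atoms: iodomethane, CI
Why: Fráter–Seebach alkylation of the malate dianion: methyl iodide enters anti to the substituent on the carbinol carbon, giving the anti (2S,3R) product and thus C17 of the target.

Step 20
Reactants: 27 dimethyl (2S,3R)-2-hydroxy-3-methylbutanedioate
Product: 28 (2S,3R)-2-hydroxy-3-methylbutanedioic acid
Conditions: LiOH, THF/H2O, 0 → 23 °C; then aq. HCl to pH 1
Reagents that add atoms: lithium hydroxide, [Li+].[OH-]
Why: saponification under mild conditions; neither stereocentre is affected.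

Step 21
Reactants: 28 (2S,3R)-2-hydroxy-3-methylbutanedioic acid
Product: 29 (2R)-2-[(2S,4S)-2-tert-butyl-5-oxo-1,3-dioxolan-4-yl]propanoic acid
Conditions: pivalaldehyde, TsOH·H2O (cat.), H2SO4 (cat.), pentane, reflux with water separation; crystallisation
Reagents that add atoms: pivalaldehyde, CC(C)(C)C=O
Why: acetalisation of the α-hydroxy acid gives the five-membered dioxolanone in preference to the six-membered dioxanone, and the cis isomer (tert-butyl cis to the side chain) is favoured and crystallised; the acetal carbon now stores the C8 configuration.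

Step 22
Reactants: 25 C9 aldehyde; 29 (2R)-2-[(2S,4S)-2-tert-butyl-5-oxo-1,3-dioxolan-4-yl]propanoic acid
Product: 31 9-O-triethylsilyl aldol adduct (C19 acid), via aldol hydroxy acid 30 (not isolated)
Conditions: 29, LiN(iPr)2 (2.1 equiv), THF/DMPU, −78 °C; 25, −78 °C, 1 h; TESOTf (2.5 equiv), −78 → −40 °C; aq. NaHCO3, then pH 5 work-up
Reagents that add atoms: triethylsilyl trifluoromethanesulfonate, CC[Si](CC)(CC)OS(=O)(=O)C(F)(F)F
Why: aldol addition with self-regeneration of the stereocentre: the dioxolanone enolate (the carboxylate shields C17–H) is attacked on the face opposite the tert-butyl group, which sets C8, and Felkin–Anh addition anti to the quaternary C1 (the largest α-substituent, C11 being sp2) sets C9; the silyl triflate traps the aldolate before retro-aldol or lactonisation.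

Step 23
Reactants: 31 9-O-triethylsilyl aldol adduct
Product: 32 11,20-epoxide
Conditions: mCPBA (1.3 equiv), Na2HPO4, CH2Cl2, 0 °C
Reagents that add atoms: 3-chloroperbenzoic acid, OOC(=O)c1cccc(Cl)c1
Why: Prilezhaev epoxidation: the peracid attacks the exocyclic alkene along the equatorial direction from the α-face because axial approach on the β-face is blocked by the syn-axial C15 methyl of the locked chair, giving O11 α and C20 β as in the target; the iodoalkene is too electron-poor to react.

Step 24
Reactants: 32 11,20-epoxide (dioxolanone)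
Product: 33 C7 N-methoxy-N-methylamide with free C8 hydroxyl
Conditions: MeNH(OMe)·HCl (3 equiv), iPrMgCl (7 equiv), THF, −20 → 0 °C
Reagents that add atoms: N,O-dimethylhydroxylamine hydrochloride, CNOC.Cl
Why: aminolysis of the activated acylal carbonyl by the chloromagnesium amide (Weinreb amide formation) with loss of pivalaldehyde; the carboxylate and the epoxide do not react at this temperature and no stereocentre is touched.

Step 25
Reactants: 33 C7 N-methoxy-N-methylamide
Product: 35 C7 aldehyde C19 methyl ester, via aldehyde acid 34 (not isolated)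
Conditions: iBu2AlH (3.5 equiv), THF, −78 °C; aq. KNaC4H4O6 work-up; then TMSCHN2, MeOH/toluene, 0 °C
Reagents that add atoms: (trimethylsilyl)diazomethane, C[Si](C)(C)C=[N+]=[N-]
Why: iBu2AlH reduces the Weinreb amide to the aldehyde through a stable chelated tetrahedral intermediate while the aluminium carboxylate is not reduced; the acid is then esterified so that lactonisation can follow ring closure.

Step 26
Reactants: 35 C7 aldehyde C19 methyl ester
Product: 37 tricyclic lactone (rings A and B and γ-lactone; silyl groups retained), via hydroxy ester 36 (not isolated)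
Conditions: CrCl2 (10 equiv), NiCl2 (0.5 mol %), DMSO/THF (3:1), 0.002 M, 23 °C; aqueous work-up; then Et3N, DMAP (cat.), CH2Cl2, 23 °C
Reagents that add atoms: none
Why: Nozaki–Hiyama–Kishi reaction: the alkenylchromium species formed from the Z-iodide (nickel-catalysed, geometry retained) adds to the C7 aldehyde at high dilution to close the ten-membered ring B; Felkin–Anh addition anti to the C8 oxygen and past the smaller C17 branch should give the (7S)-alcohol, which lactonises on C19 (five-membered ring) under mild base.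

Step 27
Reactants: 37 tricyclic lactone
Product: 38 2,8,9,14-tetraol
Conditions: Bu4NF (5 equiv), AcOH (5 equiv), THF, 0 → 23 °C
Reagents that add atoms: none
Why: fluoride cleavage of the silylene acetal and the triethylsilyl ether; buffering with acetic acid protects the epoxide and the β-hydroxy lactone.

Step 28
Reactants: 38 2,8,9,14-tetraol
Product: 39 target
Conditions: Ac2O, pyridine, DMAP (cat.), CH2Cl2, 0 → 23 °C
Reagents that add atoms: acetic anhydride, CC(=O)OC(C)=O
Why: acetylation of the three secondary hydroxyls (C2, C9, C14); the tertiary C8 hydroxyl is not acylated under these conditions.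

## Compound list

1 | methyl (S)-3-hydroxybutanoate | C[C@H](O)CC(=O)OC | starting material
2 | methyl (2S,3S)-3-hydroxy-2-methylbutanoate | COC(=O)[C@@H](C)[C@H](C)O | intermediate
3 | 2-bromo-N,N-dimethylacetamide | BrCC(=O)N(C)C | starting material
4 | methyl (2S,3S)-2-[2-(dimethylamino)-2-oxoethyl]-3-hydroxy-2-methylbutanoate | COC(=O)[C@@](C)(CC(=O)N(C)C)[C@H](C)O | intermediate
5 | methyl (2S)-2-acetyl-4-(dimethylamino)-2-methyl-4-oxobutanoate | COC(=O)[C@@](C)(CC(=O)N(C)C)C(C)=O | intermediate
6 | prop-2-yn-1-ol | C#CCO | starting material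
7 | (Z)-3-iodo-2-methylprop-2-en-1-ol | OC/C(C)=C\I | intermediate
8 | (Z)-3-bromo-1-iodo-2-methylprop-1-ene | BrC/C(C)=C\I | intermediate
9 | methyl (2S,6Z)-2-[2-(dimethylamino)-2-oxoethyl]-7-iodo-2,6-dimethyl-3-oxohept-6-enoate | COC(=O)[C@@](C)(CC(=O)N(C)C)C(=O)CC/C(C)=C\I | intermediate
10 | methyl (2S,3R,6Z)-2-[2-(dimethylamino)-2-oxoethyl]-3-hydroxy-7-iodo-2,6-dimethylhept-6-enoate | COC(=O)[C@@](C)(CC(=O)N(C)C)[C@H](O)CC/C(C)=C\I | intermediate
11 | 3-O-trimethylsilyl ether of 10 (C1 and C2 as in the target; C14 methyl ester; C10 H2 next to the amide C9) | COC(=O)[C@@](C)(CC(=O)N(C)C)[C@H](O[Si](C)(C)C)CC/C(C)=C\I | intermediate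
12 | 1-methoxypropa-1,2-diene | COC=C=C | starting material
13 | tert-butyl(1-methoxypropa-1,2-dien-1-yl)dimethylsilane | COC(=C=C)[Si](C)(C)C(C)(C)C | intermediate (not isolated)
14 | 1-[tert-butyl(dimethyl)silyl]prop-2-en-1-one | C=CC(=O)[Si](C)(C)C(C)(C)C | intermediate
15 | lithium alkoxide from 1,2-addition of the C10 enolate to the acylsilane (C10–C11 formed) | COC(=O)[C@@](C)(C(C(=O)N(C)C)C([O-])(C=C)[Si](C)(C)C(C)(C)C)[C@H](O[Si](C)(C)C)CC/C(C)=C\I.[Li+] | intermediate (not isolated)
16 | siloxyallyl lithium after the 1,2-Brook shift (carbanion at C13) | COC(=O)[C@@](C)(C(C(=O)N(C)C)C(O[Si](C)(C)C(C)(C)C)=C[CH2-])[C@H](O[Si](C)(C)C)CC/C(C)=C\I.[Li+] | intermediate (not isolated)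
17 | ring-A ketone: 4-(tert-butyldimethylsilyloxy)cyclohex-3-en-1-one (C14 ketone, Δ11(12) enol silane) with CONMe2 on C10 and, on C1, methyl and the (1R,4Z)-5-iodo-4-methyl-1-(trimethylsilyloxy)pent-4-enyl chain; C10 epimers | O=C1CC=C(O[Si](C)(C)C(C)(C)C)C(C(=O)N(C)C)[C@@]1(C)[C@H](O[Si](C)(C)C)CC/C(C)=C\I | intermediate
18 | (14S)-2,14-diol of the same skeleton (enol silane and amide retained); C10 epimers | O[C@H]1CC=C(O[Si](C)(C)C(C)(C)C)C(C(=O)N(C)C)[C@@]1(C)[C@H](O)CC/C(C)=C\I | intermediate
19 | 2,14-O-di-tert-butylsilylene acetal of 18; C10 epimers | CC(C)(C)[Si]1(C(C)(C)C)O[C@H]2CC=C(O[Si](C)(C)C(C)(C)C)C(C(=O)N(C)C)[C@@]2(C)[C@H](O1)CC/C(C)=C\I | intermediate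
20 | C9 primary alcohol (amide reduced); C10 epimers | CC(C)(C)[Si]1(C(C)(C)C)O[C@H]2CC=C(O[Si](C)(C)C(C)(C)C)C(CO)[C@@]2(C)[C@H](O1)CC/C(C)=C\I | intermediate
21 | 9-O-(4-methoxybenzyl) ether of 20; C10 epimers | CC(C)(C)[Si]1(C(C)(C)C)O[C@H]2CC=C(O[Si](C)(C)C(C)(C)C)C(COCc3ccc(OC)cc3)[C@@]2(C)[C@H](O1)CC/C(C)=C\I | intermediate
22 | C11 ketone, C10 as in the target (CH2OPMB equatorial) | CC(C)(C)[Si]1(C(C)(C)C)O[C@H]2CCC(=O)[C@H](COCc3ccc(OC)cc3)[C@@]2(C)[C@H](O1)CC/C(C)=C\I | intermediate
23 | C11 exocyclic methylene compound | CC(C)(C)[Si]1(C(C)(C)C)O[C@H]2CCC(=C)[C@H](COCc3ccc(OC)cc3)[C@@]2(C)[C@H](O1)CC/C(C)=C\I | intermediate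
24 | C9 primary alcohol with C11 methylene | CC(C)(C)[Si]1(C(C)(C)C)O[C@H]2CCC(=C)[C@H](CO)[C@@]2(C)[C@H](O1)CC/C(C)=C\I | intermediate
25 | C9 aldehyde with C11 methylene | CC(C)(C)[Si]1(C(C)(C)C)O[C@H]2CCC(=C)[C@H](C=O)[C@@]2(C)[C@H](O1)CC/C(C)=C\I | intermediate
26 | dimethyl (S)-malate | COC(=O)C[C@H](O)C(=O)OC | starting material
27 | dimethyl (2S,3R)-2-hydroxy-3-methylbutanedioate | COC(=O)[C@H](C)[C@H](O)C(=O)OC | intermediate
28 | (2S,3R)-2-hydroxy-3-methylbutanedioic acid | OC(=O)[C@H](C)[C@H](O)C(=O)O | intermediate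
29 | (2R)-2-[(2S,4S)-2-tert-butyl-5-oxo-1,3-dioxolan-4-yl]propanoic acid | CC(C)(C)[C@H]1O[C@@H]([C@@H](C)C(=O)O)C(=O)O1 | intermediate
30 | aldol adduct: (9R)-hydroxy acid with C8 quaternary in the dioxolanone (formed as its dilithium salt) | CC(C)(C)[Si]1(C(C)(C)C)O[C@H]2CCC(=C)[C@H]([C@@H](O)[C@]3(O[C@H](C(C)(C)C)OC3=O)[C@@H](C)C(=O)O)[C@@]2(C)[C@H](O1)CC/C(C)=C\I | intermediate (not isolated)
31 | 9-O-triethylsilyl ether of 30 (C19 acid) | CC(C)(C)[Si]1(C(C)(C)C)O[C@H]2CCC(=C)[C@H]([C@@H](O[Si](CC)(CC)CC)[C@]3(O[C@H](C(C)(C)C)OC3=O)[C@@H](C)C(=O)O)[C@@]2(C)[C@H](O1)CC/C(C)=C\I | intermediate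
32 | 11,20-epoxide of 31 (O11 α, C20 β) | CC(C)(C)[Si]1(C(C)(C)C)O[C@H]2CC[C@]4(CO4)[C@H]([C@@H](O[Si](CC)(CC)CC)[C@]3(O[C@H](C(C)(C)C)OC3=O)[C@@H](C)C(=O)O)[C@@]2(C)[C@H](O1)CC/C(C)=C\I | intermediate
33 | C7 N-methoxy-N-methylamide, free C8 hydroxyl, C19 acid | CC(C)(C)[Si]1(C(C)(C)C)O[C@H]2CC[C@]4(CO4)[C@H]([C@@H](O[Si](CC)(CC)CC)[C@@](O)(C(=O)N(C)OC)[C@@H](C)C(=O)O)[C@@]2(C)[C@H](O1)CC/C(C)=C\I | intermediate
34 | C7 aldehyde C19 acid | CC(C)(C)[Si]1(C(C)(C)C)O[C@H]2CC[C@]4(CO4)[C@H]([C@@H](O[Si](CC)(CC)CC)[C@@](O)(C=O)[C@@H](C)C(=O)O)[C@@]2(C)[C@H](O1)CC/C(C)=C\I | intermediate (not isolated)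
35 | C7 aldehyde C19 methyl ester | CC(C)(C)[Si]1(C(C)(C)C)O[C@H]2CC[C@]4(CO4)[C@H]([C@@H](O[Si](CC)(CC)CC)[C@@](O)(C=O)[C@@H](C)C(=O)OC)[C@@]2(C)[C@H](O1)CC/C(C)=C\I | intermediate
36 | ring-B (7S)-allylic alcohol with C19 methyl ester (5Z) | CC(C)(C)[Si]4(C(C)(C)C)O[C@H]1CC[C@]2(CO2)[C@@H]2[C@@H](O[Si](CC)(CC)CC)[C@](O)([C@@H](C)C(=O)OC)[C@@H](O)/C=C(/C)CC[C@@H](O4)[C@@]12C | intermediate (not isolated)
37 | tricyclic lactone: 2,14-O-di-tert-butylsilylene-9-O-triethylsilyl derivative of the tetraol | CC(C)(C)[Si]4(C(C)(C)C)O[C@H]1CC[C@]2(CO2)[C@@H]2[C@@H](O[Si](CC)(CC)CC)[C@@]3(O)[C@H](/C=C(/C)CC[C@@H](O4)[C@@]12C)OC(=O)[C@@H]3C | intermediate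
38 | 2,8,9,14-tetraol | O[C@H]1CC[C@]2(CO2)[C@@H]2[C@@H](O)[C@@]3(O)[C@H](/C=C(/C)CC[C@@H](O)[C@@]12C)OC(=O)[C@@H]3C | intermediate
39 | target | CC(=O)O[C@H]1CC[C@]2(CO2)[C@@H]2[C@@H](OC(C)=O)[C@@]3(O)[C@H](/C=C(/C)CC[C@@H](OC(C)=O)[C@@]12C)OC(=O)[C@@H]3C | target

## Step count and risks

Total step count: 28. Longest linear sequence: 22 steps (1, 2, 3, 6, 7, 8, 10–18, 22–28).

**1. Step 10 (Proposed new method).**
What may go wrong: conjugate addition of the enolate to the acylsilane instead of carbonyl addition; lactonisation of the α-silyl alkoxide onto the C14 ester before the Brook shift; or proton transfer that quenches the siloxyallyl anion before ring closure.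
Fallback (known chemistry), setting out from 11 and coming back at 22: the lithium enolate of 11 (LiN(iPr)2, THF, −78 °C) is added to methyl 4-oxobutanoate, and the aldolate is silylated in the flask with triethylsilyl triflate to give the C11 triethylsilyl ether aldol adduct F1. KOtBu in THF closes ring A by Dieckmann condensation of the C13 ester enolate on the C14 ester to give the β-keto ester F2. Me3SnOH in 1,2-dichloroethane at 80 °C hydrolyses the C13 ester, and the β-keto acid loses CO2 to give the ring-A ketone F3. Corey–Bakshi–Shibata reduction as in step 11, with methanolic K2CO3 work-up, gives the diol F4; tBu2Si(OTf)2 gives the silylene acetal F5; LiNH2BH3 gives the primary alcohol F6; and NaH with 4-methoxybenzyl chloride gives the ether F7. Pyridinium p-toluenesulfonate in methanol frees the C11 hydroxyl to give the alcohol F8. Dess–Martin oxidation followed by equilibration with DBU gives 22. F1–F8 are mixtures at C10 and C11, which converge at 22.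

**2. Step 26.**
What may go wrong: slow ring closure with intermolecular coupling, and poor facial selectivity at C7 if the free C8 hydroxyl chelates chromium.
Fallback, setting out from 35 and coming back at 37: the chromium-mediated closure is run under slow addition, and the crude mixture of 36 and its C7 epimer is oxidised at once with Dess–Martin periodinane to the ring-B enone F9. Zn(BH4)2 in Et2O at −30 °C then reduces the ketone under chelation between O7 and the C8 hydroxyl, with hydride arriving past the smaller C17 branch, to give 36, which lactonises to 37 as in the main route.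

**3. Step 22.**
What may go wrong: poor facial selectivity at C9 (addition against the Felkin–Anh sense) with the hindered α-branched aldehyde.

## Further compounds

F1 | step 10 | aldol adduct of 11 with methyl 4-oxobutanoate, C11 triethylsilyl ether | COC(=O)[C@@](C)(C(C(=O)N(C)C)C(O[Si](CC)(CC)CC)CCC(=O)OC)[C@H](O[Si](C)(C)C)CC/C(C)=C\I
F2 | step 10 | ring-A β-keto ester (C14 ketone, C13 methyl ester, C11 triethylsilyloxy) | COC(=O)C1CC(O[Si](CC)(CC)CC)C(C(=O)N(C)C)[C@@](C)([C@H](O[Si](C)(C)C)CC/C(C)=C\I)C1=O
F3 | step 10 | ring-A C14 ketone with C11 triethylsilyloxy group | O=C1CCC(O[Si](CC)(CC)CC)C(C(=O)N(C)C)[C@@]1(C)[C@H](O[Si](C)(C)C)CC/C(C)=C\I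
F4 | step 10 | (14S)-2,14-diol with C11 triethylsilyloxy group | O[C@H]1CCC(O[Si](CC)(CC)CC)C(C(=O)N(C)C)[C@@]1(C)[C@H](O)CC/C(C)=C\I
F5 | step 10 | 2,14-O-di-tert-butylsilylene acetal of F4 | CC(C)(C)[Si]1(C(C)(C)C)O[C@H]2CCC(O[Si](CC)(CC)CC)C(C(=O)N(C)C)[C@@]2(C)[C@H](O1)CC/C(C)=C\I
F6 | step 10 | C9 primary alcohol from F5 | CC(C)(C)[Si]1(C(C)(C)C)O[C@H]2CCC(O[Si](CC)(CC)CC)C(CO)[C@@]2(C)[C@H](O1)CC/C(C)=C\I
F7 | step 10 | 9-O-(4-methoxybenzyl) ether of F6 | CC(C)(C)[Si]1(C(C)(C)C)O[C@H]2CCC(O[Si](CC)(CC)CC)C(COCc3ccc(OC)cc3)[C@@]2(C)[C@H](O1)CC/C(C)=C\I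
F8 | step 10 | C11 alcohol from F7 | CC(C)(C)[Si]1(C(C)(C)C)O[C@H]2CCC(O)C(COCc3ccc(OC)cc3)[C@@]2(C)[C@H](O1)CC/C(C)=C\I
F9 | step 26 | ring-B enone (C7 ketone, C19 methyl ester) | CC(C)(C)[Si]4(C(C)(C)C)O[C@H]1CC[C@]2(CO2)[C@@H]2[C@@H](O[Si](CC)(CC)CC)[C@](O)([C@@H](C)C(=O)OC)C(=O)/C=C(/C)CC[C@@H](O4)[C@@]12C
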